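**Retrosynthetic overview**

1. Pharbinilic acid ⇐ hydroxy acid 33 (C7 oxidation) ⇐ enone 29 (C15 deoxygenation) ⇐ keto phosphonate 27: ring D is closed last, through C15–C16, by acylation of a C16 phosphonate carbanion with the C15 lactone carbonyl; C17 comes from formaldehyde.
2. 27 ⇐ hydroxy lactone 26 ⇐ cycloadduct 22: the C9–O–C13 bridge is opened at the benzylic C9–O bond (C13 keeps the oxygen as the tertiary alcohol) and C9–H is then set by directed hydrogenation.
3. 22 ⇐ furan 21 by an intramolecular furan Diels–Alder reaction that closes ring B (C8–C9) and ring C (C13–C14) together and sets C8 and C13 from the single stereocentre C6.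
4. Enabling feature: in ring C the oxygenated C13 and the benzylic C9 are 1,4-related, so C9–C11–C12–C13 with the C13 oxygen is a 2,5-disubstituted furan; the quaternary C8 with its CH2 (C14) is the exocyclic alkene of an α-methylene γ-lactone that ties C7 to C15 on one face of ring B.
5. 21 ⇐ aryl chloride 16 + furylboronate 20; 16 ⇐ 2,4-dihydroxy-3-methylbenzaldehyde, ethyl diazoacetate and 4-bromofuran-2(5H)-one. Ring order: benzofuran (ring A) first, then rings B and C together, then ring D.

Key step: step 10

Remark: gibberellane numbering is used for the non-aromatic carbons (C6 benzylic CH bearing C7; C8 quaternary; C9 benzylic ring-fusion CH; C11, C12; C13 carbinol; C14 bridging CH2; C15; C16; C17 =CH2), and it is assumed that diethyl (furan-2-ylmethyl)phosphonate is made (step 7) rather than bought.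

**Route**

Step 1
Reactants: 1 2,4-dihydroxy-3-methylbenzaldehyde
Product: 2 5-chloro-2,4-dihydroxy-3-methylbenzaldehyde
Conditions: NCS, MeCN, 40 °C
Reagents that add atoms: N-chlorosuccinimide, O=C1CCC(=O)N1Cl
Why: Electrophilic aromatic chlorination should go to C5, the only free position that is ortho to one hydroxyl and para to the other.

Step 2
Reactants: 2 5-chloro-2,4-dihydroxy-3-methylbenzaldehyde
Product: 3 6-chloro-4-formyl-3-hydroxy-2-methylphenyl trifluoromethanesulfonate
Conditions: PhNTf2 (1.05 equiv), Et3N, CH2Cl2, 0 °C to rt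
Reagents that add atoms: N-phenylbis(trifluoromethanesulfonimide), O=S(=O)(N(c1ccccc1)S(=O)(=O)C(F)(F)F)C(F)(F)F
Why: O-Sulfonylation should take the more acidic 4-hydroxyl, because the 2-hydroxyl is held in a hydrogen bond to the aldehyde, as in the usual selective 4-O-functionalisation of 2,4-dihydroxybenzaldehydes.

Step 3
Reactants: 3 6-chloro-4-formyl-3-hydroxy-2-methylphenyl trifluoromethanesulfonate; 4 ethyl diazoacetate
Product: 6 ethyl 5-chloro-7-methyl-6-(trifluoromethylsulfonyloxy)-1-benzofuran-3-carboxylate, via hemiacetal 5 (not isolated)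
Conditions: HBF4·OEt2 (cat.), CH2Cl2, rt; then conc. H2SO4, rt
Reagents that add atoms: none
Why: Acid-catalysed Roskamp-type addition of the diazo ester to the salicylaldehyde with 1,2-aryl shift should give the 2-hydroxy-2,3-dihydrobenzofuran-3-carboxylate, which dehydrates to the benzofuran; the aryl triflate and chloride are inert.

Step 4
Reactants: 6 ethyl 5-chloro-7-methyl-6-(trifluoromethylsulfonyloxy)-1-benzofuran-3-carboxylate; 7 bis(pinacolato)diboron; 8 4-bromofuran-2(5H)-one
Product: 10 ethyl 5-chloro-7-methyl-6-(5-oxo-2,5-dihydrofuran-3-yl)-1-benzofuran-3-carboxylate, via arylboronate 9 (not isolated)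
Conditions: Pd(dppf)Cl2 (cat.), KOAc, 1,4-dioxane, 90 °C; then 8, K3PO4 (aq), 80 °C
Reagents that add atoms: none
Why: One-pot Miyaura borylation and Suzuki–Miyaura coupling, in which the aryl triflate reacts in preference to the aryl chloride and the 4-bromobutenolide is an established coupling partner.

Step 5
Reactants: 10 ethyl 5-chloro-7-methyl-6-(5-oxo-2,5-dihydrofuran-3-yl)-1-benzofuran-3-carboxylate
Product: 11 ethyl 5-chloro-7-methyl-6-[(3R)-5-oxooxolan-3-yl]-1-benzofuran-3-carboxylate
Conditions: Cu(OAc)2 (cat.), p-tol-BINAP (cat., the antipode that gives the 3R lactone), (EtO)2MeSiH, t-BuOH, PhMe, 0 °C to rt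
Reagents that add atoms: none
Why: Asymmetric conjugate reduction of a β-aryl butenolide by a bisphosphine-ligated CuH species, which delivers hydride to one enantiotopic face of the β-carbon and so sets C6, the only stereocentre made by a chiral reagent.

Step 6
Reactants: 11 ethyl 5-chloro-7-methyl-6-[(3R)-5-oxooxolan-3-yl]-1-benzofuran-3-carboxylate; 12 N,N-dimethylmethyleneiminium iodide; 13 iodomethane
Product: 16 ethyl 5-chloro-7-methyl-6-[(3R)-4-methylidene-5-oxooxolan-3-yl]-1-benzofuran-3-carboxylate, via Mannich base 14 (not isolated), via ammonium iodide 15 (not isolated)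
Conditions: LiN(i-Pr)2 (1.05 equiv), THF, −78 °C; 12, −78 °C to rt; then 13, MeOH, rt; then NaHCO3 (aq), CH2Cl2, rt
Reagents that add atoms: none
Why: Mannich reaction of the lactone enolate, N-methylation and Hofmann-type elimination is the standard α-methylenation of γ-butyrolactones and brings in C14; C6 is β to the carbonyl and is not deprotonated.

Step 7
Reactants: 17 furan-2-ylmethanol; 18 triethyl phosphite
Product: 19 diethyl (furan-2-ylmethyl)phosphonate
Conditions: ZnI2, THF, reflux
Reagents that add atoms: none
Why: ZnI2-mediated Michaelis–Arbuzov-type conversion of an activated (furfuryl) alcohol should give the phosphonate without passing through the unstable furfuryl halide.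

Step 8
Reactants: 19 diethyl (furan-2-ylmethyl)phosphonate; 7 bis(pinacolato)diboron
Product: 20 diethyl {[5-(4,4,5,5-tetramethyl-1,3,2-dioxaborolan-2-yl)furan-2-yl]methyl}phosphonate
Conditions: [Ir(OMe)(cod)]2 (cat.), dtbpy, THF, 60 °C
Reagents that add atoms: none
Why: C–H borylation of a 2-substituted furan is selective for the free α-position.

Step 9
Reactants: 16 ethyl 5-chloro-7-methyl-6-[(3R)-4-methylidene-5-oxooxolan-3-yl]-1-benzofuran-3-carboxylate; 20 diethyl {[5-(4,4,5,5-tetramethyl-1,3,2-dioxaborolan-2-yl)furan-2-yl]methyl}phosphonate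
Product: 21 ethyl 5-{5-[(diethoxyphosphoryl)methyl]furan-2-yl}-7-methyl-6-[(3S)-4-methylidene-5-oxooxolan-3-yl]-1-benzofuran-3-carboxylate (same spatial arrangement at C6 as in 16; the descriptor changes by priority only)
Conditions: Pd(OAc)2 (cat.), XPhos, K3PO4 (aq, 0.5 M), THF, 40 °C
Reagents that add atoms: none
Why: Suzuki–Miyaura coupling of an aryl chloride with a 2-furyl pinacol boronate under a bulky biarylphosphine catalyst runs near room temperature, which should spare the α-methylene lactone.

Step 10
Reactants: 21 ethyl 5-{5-[(diethoxyphosphoryl)methyl]furan-2-yl}-7-methyl-6-[(3S)-4-methylidene-5-oxooxolan-3-yl]-1-benzofuran-3-carboxylate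
Product: 22 cycloadduct: 7-oxanorbornene (O bridge between C9 and C13; C11=C12) fused at C8–C9 to ring B; γ-lactone C15(=O)–O–C7 cis-fused to ring B at C6–C8 on the face opposite to C14 and to the O bridge; C13 carries CH2P(O)(OEt)2; ring A is the ethyl benzofuran-3-carboxylate
Conditions: PhMe, BHT (cat.), 110 °C, sealed tube
Reagents that add atoms: none
Why: Thermal intramolecular Diels–Alder reaction of a furan: the furan diene C9=C11–C12=C13 adds suprafacially to the exocyclic C8=C14 bond of the α-methylene lactone, so C8–C9 and C13–C14 form in one concerted, asynchronous step and the furan oxygen becomes the C9–O–C13 bridge. The closest known reaction type is the cycloaddition of 2-substituted furans that carry an alkene on a three-atom tether, which gives 7-oxanorbornenes fused to a five-membered ring. Ring B (five-membered, C5–C6–C8–C9–C10) closes through C8–C9 with the benzo tether forced exo (syn to the oxygen bridge), and ring C (six-membered carbocycle) closes through C13–C14. The quaternary C8 and the oxygenated C13 are controlled by the resident C6 stereocentre, because the aryl group, and with it the furan, stands on one face of the lactone ring and can reach only that face of C8=C14, which puts C15 cis to C7 and C14 on the opposite face of ring B and, through the suprafacial addition, fixes C13 relative to C8; C9 is also formed but is reset in steps 12 and 13. The step needs regioselectivity (C9 to C8, C13 to C14), secured by the short tether, diastereofacial selectivity, secured by the cis-fused lactone, and a favourable equilibrium, which the conjugated s-cis-locked dienophile and the hydrogenation of the adduct in step 11 are meant to provide.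

Step 11
Reactants: 22 cycloadduct
Product: 23 11,12-dihydro cycloadduct (7-oxanorbornane; otherwise as 22)
Conditions: H2 (1 atm), RhCl(PPh3)3 (cat.), PhH/EtOH, rt
Reagents that add atoms: none
Why: Homogeneous hydrogenation should saturate the strained cis-disubstituted C11=C12 bond without hydrogenolysis of the benzylic C9–O bond, and it removes the retro-Diels–Alder pathway.

Step 12
Reactants: 23 11,12-dihydro cycloadduct
Product: 24 ring-opened styrene: C9=C11 double bond; C13 tertiary trimethylsilyl ether; lactone, phosphonate and ring A as in 23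
Conditions: TMSOTf, Et3N, CH2Cl2, −78 to 0 °C
Reagents that add atoms: trimethylsilyl trifluoromethanesulfonate, C[Si](C)(C)OS(=O)(=O)C(F)(F)F
Why: Lewis-acid-mediated eliminative opening of the 7-oxanorbornane: silylation of the bridge oxygen ionises the tertiary benzylic C9–O bond (the C13–O bond is not benzylic and is deactivated by the β-phosphonate), and E1 loss of H11, the only β-hydrogen since C8 is quaternary, leaves the oxygen on C13 as its silyl ether.

Step 13
Reactants: 24 ring-opened styrene
Product: 26 hydroxy lactone: C9–H cis to C15 (C11 and C14 on the same face of ring B); free C13–OH; lactone and phosphonate unchanged, via silyl ether 25 (not isolated)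
Conditions: [Ir(cod)(PCy3)(py)]PF6 (cat.), H2 (1 atm), CH2Cl2, rt; then 1 M HCl, THF, 0 °C
Reagents that add atoms: none
Why: Carbonyl-directed homogeneous hydrogenation, in which the cationic catalyst is held by the lactone carbonyl on the C15 face while the C13 silyl ether shields the other face, should deliver H9 cis to C15 as the target requires; dilute acid then frees the tertiary alcohol.

Step 14
Reactants: 26 hydroxy lactone
Product: 27 ring D keto phosphonate: C15 ketone; C16 carries P(O)(OEt)2 (C16 epimers or enol); C13–OH; C7 as CH2OH; ethyl ester on ring A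
Conditions: LiN(SiMe3)2 (3.5 equiv), THF, −78 °C to rt; then NH4Cl (aq)
Reagents that add atoms: none
Why: Intramolecular Claisen (Dieckmann-type) acylation of the C16 phosphonate carbanion by the lactone carbonyl C15 closes the five-membered ring D, is driven by formation of the β-keto phosphonate enolate, and releases C7 as the primary alcohol; C15 and C16 are cis on ring C by construction in step 10.

Step 15
Reactants: 27 ring D keto phosphonate; 28 formaldehyde
Product: 29 enone: 15-oxo, C16=C17 exocyclic methylene; C13–OH; C7 as CH2OH; ethyl ester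
Conditions: 28 (37 % aq), K2CO3, THF, rt
Reagents that add atoms: none
Why: Horner–Wadsworth–Emmons olefination of formaldehyde by the β-keto phosphonate gives the α-methylene ketone; elimination toward the bridgehead C13 is excluded.

Step 16
Reactants: 29 enone
Product: 30 allylic alcohol: 15-hydroxy (C15 epimers, inconsequential), C16=C17; C13–OH; C7 as CH2OH; ethyl ester
Conditions: NaBH4, CeCl3·7H2O, MeOH, −20 °C
Reagents that add atoms: none
Why: Luche reduction gives 1,2-reduction of the enone and leaves the ester alone; the new C15 centre is removed in step 18.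

Step 17
Reactants: 30 allylic alcohol
Product: 31 7,15-bis(formate) of 30
Conditions: acetic formic anhydride, pyridine, CH2Cl2, 0 °C
Reagents that add atoms: acetic formic anhydride, CC(=O)OC=O
Why: Acylation converts the secondary allylic alcohol into the formate needed for reduction and caps the primary alcohol, while the hindered bridgehead tertiary alcohol is expected to stay free.

Step 18
Reactants: 31 7,15-bis(formate)
Product: 33 hydroxy acid: exocyclic C16=C17, C15 as CH2, C13–OH, C7 as CH2OH, free benzofuran-3-carboxylic acid, via formate ester 32 (not isolated)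
Conditions: Pd(OAc)2 (cat.), n-Bu3P, THF, 60 °C; then LiOH, THF/MeOH/H2O, rt; then 1 M HCl
Reagents that add atoms: lithium hydroxide, [Li+].[OH-]
Why: Tsuji–Trost-type decarboxylative reduction of the allylic formate, in which the π-allyl intermediate takes hydride at its more substituted terminus C15 and so leaves the 1,1-disubstituted C16=C17 alkene; saponification then cleaves the C7 formate and the ethyl ester.

Step 19
Reactants: 33 hydroxy acid
Product: 34 pharbinilic acid
Conditions: TEMPO (cat.), PhI(OAc)2, MeCN/H2O (1:1), rt
Reagents that add atoms: water, O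
Why: Nitroxyl-catalysed oxidation takes the primary alcohol through the aldehyde hydrate to the carboxylic acid under near-neutral conditions, which should leave the tertiary allylic alcohol, the alkene and the C6 configuration untouched.

**Compound list**

1 | 2,4-dihydroxy-3-methylbenzaldehyde | O=Cc1ccc(O)c(C)c1O | starting material
2 | 5-chloro-2,4-dihydroxy-3-methylbenzaldehyde | O=Cc1cc(Cl)c(O)c(C)c1O | intermediate
3 | 6-chloro-4-formyl-3-hydroxy-2-methylphenyl trifluoromethanesulfonate | O=Cc1cc(Cl)c(OS(=O)(=O)C(F)(F)F)c(C)c1O | intermediate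
4 | ethyl diazoacetate | CCOC(=O)C=[N+]=[N-] | starting material
5 | ethyl 5-chloro-2-hydroxy-7-methyl-6-(trifluoromethylsulfonyloxy)-2,3-dihydro-1-benzofuran-3-carboxylate (hemiacetal, diastereomer mixture, not isolated) | CCOC(=O)C1C(O)Oc2c(C)c(OS(=O)(=O)C(F)(F)F)c(Cl)cc12 | intermediate
6 | ethyl 5-chloro-7-methyl-6-(trifluoromethylsulfonyloxy)-1-benzofuran-3-carboxylate | CCOC(=O)c1coc2c(C)c(OS(=O)(=O)C(F)(F)F)c(Cl)cc12 | intermediate
7 | bis(pinacolato)diboron | CC1(C)OB(OC1(C)C)B1OC(C)(C)C(C)(C)O1 | starting material
8 | 4-bromofuran-2(5H)-one | O=C1C=C(Br)CO1 | starting material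
9 | ethyl 5-chloro-7-methyl-6-(4,4,5,5-tetramethyl-1,3,2-dioxaborolan-2-yl)-1-benzofuran-3-carboxylate (not isolated) | CCOC(=O)c1coc2c(C)c(B3OC(C)(C)C(C)(C)O3)c(Cl)cc12 | intermediate
10 | ethyl 5-chloro-7-methyl-6-(5-oxo-2,5-dihydrofuran-3-yl)-1-benzofuran-3-carboxylate | CCOC(=O)c1coc2c(C)c(C3=CC(=O)OC3)c(Cl)cc12 | intermediate
11 | ethyl 5-chloro-7-methyl-6-[(3R)-5-oxooxolan-3-yl]-1-benzofuran-3-carboxylate | CCOC(=O)c1coc2c(C)c([C@H]3CC(=O)OC3)c(Cl)cc12 | intermediate
12 | N,N-dimethylmethyleneiminium iodide | C=[N+](C)C.[I-] | starting material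
13 | iodomethane | CI | starting material
14 | ethyl 5-chloro-6-[(3R)-4-(dimethylaminomethyl)-5-oxooxolan-3-yl]-7-methyl-1-benzofuran-3-carboxylate (aminomethyl trans to aryl, not isolated) | CCOC(=O)c1coc2c(C)c([C@H]3[C@H](CN(C)C)C(=O)OC3)c(Cl)cc12 | intermediate
15 | trimethylammonium iodide of 14 (not isolated) | CCOC(=O)c1coc2c(C)c([C@H]3[C@H](C[N+](C)(C)C)C(=O)OC3)c(Cl)cc12.[I-] | intermediate
16 | ethyl 5-chloro-7-methyl-6-[(3R)-4-methylidene-5-oxooxolan-3-yl]-1-benzofuran-3-carboxylate | CCOC(=O)c1coc2c(C)c([C@H]3C(=C)C(=O)OC3)c(Cl)cc12 | intermediate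
17 | furan-2-ylmethanol | OCc1ccco1 | starting material
18 | triethyl phosphite | CCOP(OCC)OCC | starting material
19 | diethyl (furan-2-ylmethyl)phosphonate | CCOP(=O)(OCC)Cc1ccco1 | intermediate
20 | diethyl {[5-(4,4,5,5-tetramethyl-1,3,2-dioxaborolan-2-yl)furan-2-yl]methyl}phosphonate | CCOP(=O)(OCC)Cc1ccc(B2OC(C)(C)C(C)(C)O2)o1 | intermediate
21 | ethyl 5-{5-[(diethoxyphosphoryl)methyl]furan-2-yl}-7-methyl-6-[(3S)-4-methylidene-5-oxooxolan-3-yl]-1-benzofuran-3-carboxylate | CCOC(=O)c1coc2c(C)c([C@H]3C(=C)C(=O)OC3)c(-c3ccc(CP(=O)(OCC)OCC)o3)cc12 | intermediate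
22 | cycloadduct: C9–O–C13 bridged 7-oxanorbornene (C11=C12) fused to ring B; 15,7-γ-lactone on the ring B face opposite C14 and the O bridge; C13–CH2P(O)(OEt)2; ethyl ester | O=C1OC[C@H]2c3c(C)c4occ(C(=O)OCC)c4cc3[C@@]34O[C@@](CP(=O)(OCC)OCC)(C=C3)C[C@]124 | intermediate
23 | 11,12-dihydro derivative of 22 | O=C1OC[C@H]2c3c(C)c4occ(C(=O)OCC)c4cc3[C@@]34O[C@@](CP(=O)(OCC)OCC)(CC3)C[C@]124 | intermediate
24 | styrene silyl ether: C9=C11; C13–OSiMe3; lactone and phosphonate retained | O=C1OC[C@H]2c3c(C)c4occ(C(=O)OCC)c4cc3C3=CC[C@](CP(=O)(OCC)OCC)(O[Si](C)(C)C)C[C@]123 | intermediate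
25 | 24 hydrogenated at C9=C11, H9 cis to C15 (silyl ether, not isolated) | O=C1OC[C@H]2c3c(C)c4occ(C(=O)OCC)c4cc3[C@@H]3CC[C@](CP(=O)(OCC)OCC)(O[Si](C)(C)C)C[C@]123 | intermediate
26 | hydroxy lactone: 25 with free C13–OH | O=C1OC[C@H]2c3c(C)c4occ(C(=O)OCC)c4cc3[C@@H]3CC[C@](CP(=O)(OCC)OCC)(O)C[C@]123 | intermediate
27 | ring D keto phosphonate: 15-oxo; C16–P(O)(OEt)2 (epimers or enol); C13–OH; C7 CH2OH; ethyl ester | CCOP(=O)(OCC)C1C(=O)[C@]23C[C@@]1(O)CC[C@H]2c1cc2c(C(=O)OCC)coc2c(C)c1[C@@H]3CO | intermediate
28 | formaldehyde | C=O | starting material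
29 | enone: 15-oxo-16-methylidene; C13–OH; C7 CH2OH; ethyl ester | C=C1C(=O)[C@]23C[C@@]1(O)CC[C@H]2c1cc2c(C(=O)OCC)coc2c(C)c1[C@@H]3CO | intermediate
30 | allylic alcohol: 15-hydroxy-16-methylidene (C15 epimers); C13–OH; C7 CH2OH; ethyl ester | C=C1C(O)[C@]23C[C@@]1(O)CC[C@H]2c1cc2c(C(=O)OCC)coc2c(C)c1[C@@H]3CO | intermediate
31 | 7,15-bis(formate) of 30 | C=C1C(OC=O)[C@]23C[C@@]1(O)CC[C@H]2c1cc2c(C(=O)OCC)coc2c(C)c1[C@@H]3COC=O | intermediate
32 | 15-deoxy compound: C7 formate, ethyl ester (not isolated) | C=C1C[C@]23C[C@@]1(O)CC[C@H]2c1cc2c(C(=O)OCC)coc2c(C)c1[C@@H]3COC=O | intermediate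
33 | hydroxy acid: pharbinilic acid with C7 as CH2OH | C=C1C[C@]23C[C@@]1(O)CC[C@H]2c1cc2c(C(=O)O)coc2c(C)c1[C@@H]3CO | intermediate
34 | pharbinilic acid | C=C1C[C@]23C[C@@]1(O)CC[C@H]2c1cc2c(C(=O)O)coc2c(C)c1[C@@H]3C(=O)O | target

**Step count**

Total: 19 steps. Longest linear sequence: 17 steps (steps 1–6 and 9–19, from 1 to 34); steps 7 and 8 form the side branch to 20.

**Steps most likely to fail, with fallbacks**

Step 10. The cycloaddition may stall or revert before the adduct can be hydrogenated, because furan aromaticity and aryl–furan conjugation are lost in 22. Fallback: setting out from 21, the ring construction is run as a silyl-triflate-triggered stepwise cycloaddition in the presence of a hydride donor (TMSOTf, Et3SiH, CH2Cl2, −78 to −20 °C). The adduct is then ionised at the benzylic C9–O bond as soon as it forms, the C9–C11–C12 allyl cation is reduced at C12 by the silane (ionic hydrogenation), and the sequence comes back to the route at silyl ether 24, so that 22 and 23 never have to accumulate. No compound outside the list is made (F0).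

Step 13. Hydrogen may be delivered from the C14 face (poor facial selectivity, giving the C9 epimer), or the catalyst may be inhibited by the phosphonate. Fallback: setting out from 24, a hydrogen-atom-transfer hydrogenation (Mn(dpm)3 cat., PhSiH3, t-BuOOH, i-PrOH, rt) replaces the directed metal-hydride addition. The stepwise radical path puts the first hydrogen on C11 and lets the planar benzylic C9 radical take the second hydrogen under product-like control, which favours the less strained cis ring fusion between the indane ring B and ring C. It comes back to the route at 25, which is desilylated to 26 as in step 13. No compound outside the list is made (F0).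

Step 14. The C16 carbanion may fail to add to the hindered lactone carbonyl, or the Claisen equilibrium may return to the lactone through re-attack of the released C7 alkoxide. Fallback: setting out from 26, the lactone is opened with MeNH(OMe)·HCl and AlMe3 (CH2Cl2, 0 °C to rt) to the N-methoxy-N-methylamide F1. The primary C7 hydroxyl is capped (TBSCl, imidazole, DMF) to give silyl ether F2. LiN(SiMe3)2 (THF, −78 °C to rt; then NH4Cl) then closes ring D irreversibly through the chelated tetrahedral intermediate to the silylated keto phosphonate F3. HF·pyridine (THF, 0 °C) removes the silyl group and comes back to the route at 27.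

**Further compounds**

F0 | step 10 | none | none
F0 | step 13 | none | none
F1 | step 14 | N-methoxy-N-methylamide: C15 carboxamide on C8; free C7 CH2OH and C13–OH; phosphonate and ethyl ester as in 26 | CON(C)C(=O)[C@]12C[C@](O)(CP(=O)(OCC)OCC)CC[C@H]1c1cc3c(C(=O)OCC)coc3c(C)c1[C@@H]2CO
F2 | step 14 | silyl ether: C7-O-tert-butyldimethylsilyl derivative of F1 | CON(C)C(=O)[C@]12C[C@](O)(CP(=O)(OCC)OCC)CC[C@H]1c1cc3c(C(=O)OCC)coc3c(C)c1[C@@H]2CO[Si](C)(C)C(C)(C)C
F3 | step 14 | keto phosphonate: C7-O-tert-butyldimethylsilyl derivative of 27 | CCOP(=O)(OCC)C1C(=O)[C@]23C[C@@]1(O)CC[C@H]2c1cc2c(C(=O)OCC)coc2c(C)c1[C@@H]3CO[Si](C)(C)C(C)(C)C
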